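The constants put Z first: in spring, at the start, 370 parts of E sit bound as Z.E for each part left free, so I take that balance as settled and reckon with the free E it leaves.

the same everywhere: G 0.10 M; Z 0.0500 equiv; time 2.5 min

| charge | L |
|---|---|
| spring | 0.300 equiv |
| midnight | 1.00 equiv |
| summer | 2.50 equiv |
| dusk | 8.00 equiv |

    G + L + E → J + 2 E (k1 = 20 /M²/s)
    G + L → J + E (k2 = 0.0077 /M/s)
    Z + E ⇌ Z.E, settled at all times (K3 = 74000 /M)
    J → D (k4 = 0.020 /s)
    Q ⇌ J, rate k5*(cs5 - [J]) while solid is left; crystals form when [J] > cs5 (cs5 = 0.074 M, k5 = 17 /s)

- amount of J at the end, in percent of the G charged for spring, midnight, summer, dusk, in this order
- how that number moves from the first to the last of them (hardly changes / falls, then rises / rises all the way / rises, then falls / falls all the way)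

- J is meant together with its Q
- solid, in amounts per volume of the solution: Q
- "hardly changes" means that all values lie within two and a half points (for a concentration: within two and a half percent of the largest)
- run time (spring): 2.5 min

While Z lasts, the step that needs E is held back, and the plain step, G + L giving J + E, has to supply what Z takes up. My quantity is the holding time (the induction period): the charge of Z divided by the starting rate of the plain step. In spring it is 3.61 min, longer than the run of 2.5 min, so in spring I expect Z to outlast the run, with J fed by the plain step and draining to D.

A steady feed against that drain leaves 1.10% of the G charge as J. For a ceiling, the plain step uses about 3.46% of the G charge in spring, and with that much bound to Z, the balance lets the E-fed step reach about 7.92% of the plain rate, which gives 1.18%. For a floor, I let the feed sag by the whole loss of G and by the 11.6% of L that the plain step uses, which gives 0.937%. I commit to the middle of these two bounds for spring, 1.06%.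

At midnight the holding time is 1.08 min and at dusk 0.135 min. If all G became J the moment the hold ended, the decay over the remaining time would leave 18.2% at midnight, above the spring ceiling, and 5.86% at dusk; I take these as rough floors, good as far as G is used up by the end. The dusk hold leaves 2.37 min for decay against 1.42 min at midnight, so from these three marks I commit to a row that rises, then falls.

The forecast gives 1.1%, 30%, 10% and 6.3%, rises, then falls, its spring value lying inside my bracket on the ground that “Titration never finishes”. The simulation gives 1.02%, 32.8%, 10.4% and 6.44%, rises, then falls, and spring lies between my bounds.

In spring, with the holding time of 3.61 min longer than the run, the plain step ran while Z was there, and at 2.50 min 34.7% of the Z charge was still unbound and 96.7% of the G remained. At midnight the holding time of 1.08 min had passed by 1.25 min, when unbound Z was down to 0.390% of its charge, free E stood at 0.00345 M and G still stood at 91.6%, and the E-fed step then ran, leaving G at 10.2% and J at 32.8% by 2.50 min.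

(The constants used here come from no measurement; the flask was simulated.)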